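**Retrosynthetic overview**

1. The target comes from one triple olefin cross-metathesis (three CH=CH2 groups become three CH=CMe2 groups). Before that, a double palladium-catalysed C-allylation dearomatises a 7-isobutyryl-5-methyl-2,3-dihydrobenzofuran-4,6-diol and sets the quaternary centres C5 and C7. C7 is acylated one step earlier.
2. The dihydrobenzofuran comes from forming the C3–C2 bond: a carbene at C3 (from the ortho-formyl N-tosylhydrazone of an aryl ether) alkylates the O1–CH2 group 1,5 to it. This closes the ring, sets C2, and delivers the hydroxylated side chain complete.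
3. Enabling feature: ring oxygen O1 sits on C7a, next to C3a, which carries C3. The O1–CH2 hydrogens are alpha-oxy and 1,5 to C3, and the neighbouring carbinol carbon is quaternary, so only the five-membered ring O1–C2–C3–C3a–C7a can close.
4. The aryl ether comes from phenoxide opening of (S)-2-(but-3-enyl)-2-methyloxirane; the tertiary carbinol is taken from the chiral pool as (R)-2-methylglycidol. The arene comes from 2-methylresorcinol by meta C–H borylation/oxidation (this makes O1 the unique oxygen) and ortho-formylation.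
5. Ring order: the benzene ring is bought, the dihydrofuran ring is closed in the key step, and the six-membered ring is dearomatised to the trione last.

Key step: step 8

Assumption: the facial sense of [Co(3,5-DitBu-ChenPhyrin)] in step 8 and of the Trost ligand in step 11 cannot be predicted with confidence for these new substrates; the catalyst enantiomer that gives the configuration drawn is meant. For step 11 it is fixed in a first screen, and in step 8 the enantiomeric catalyst is used if a screen shows the opposite sense.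

**Step 1**
Reactants: 1 2-methylresorcinol
Product: 2 2-methyl-1,3-bis(triisopropylsilyloxy)benzene
Conditions: TIPSCl (2.3 equiv), imidazole (5 equiv), DMF, rt to 40 °C
Reagents that add atoms: triisopropylsilyl chloride, CC(C)[Si](Cl)(C(C)C)C(C)C
Why: Imidazole-promoted silyl ether formation protects both phenols with groups that are bulky enough to steer the borylation and that carry no activated C–H bond within reach of the later carbene.

**Step 2**
Reactants: 2 2-methyl-1,3-bis(triisopropylsilyloxy)benzene
Product: 4 4-methyl-3,5-bis(triisopropylsilyloxy)phenol, via aryl pinacol boronate 3 (not isolated)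
Conditions: B2pin2 (1.0 equiv), [Ir(OMe)(cod)]2 (1.5 mol%), dtbpy (3 mol%), THF, 80 °C; then Oxone (2KHSO5·KHSO4·K2SO4), acetone/H2O, rt
Reagents that add atoms: bis(pinacolato)diboron, CC1(C)OB(OC1(C)C)B1OC(C)(C)C(C)(C)O1 (boron of intermediate 3); potassium peroxymonosulfate, [K+].[O-]S(=O)(=O)OO (oxygen of 4)
Why: Iridium-catalysed C–H borylation is sterically controlled and should take the only C–H that is not ortho to a silyloxy group, and one-pot oxidation of the C–B bond then gives the phenol, so the future ring oxygen is placed para to the methyl group without ambiguity.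

**Step 3**
Reactants: 4 4-methyl-3,5-bis(triisopropylsilyloxy)phenol
Product: 5 2-hydroxy-5-methyl-4,6-bis(triisopropylsilyloxy)benzaldehyde
Conditions: MgCl2 (2 equiv), Et3N (4 equiv), (CH2O)n (6 equiv), MeCN, reflux
Reagents that add atoms: paraformaldehyde (formaldehyde), C=O
Why: The magnesium-mediated ortho-formylation of phenols (Casnati–Skattebøl reaction) is ortho-specific through a magnesium phenoxide–formaldehyde chelate, and the two ortho positions of 4 are equivalent, so a single salicylaldehyde should result.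

**Step 4**
Reactants: 6 (R)-2-methylglycidol
Product: 7 [(2S)-2-methyloxiran-2-yl]methyl 4-methylbenzenesulfonate
Conditions: TsCl, Et3N, DMAP (cat.), CH2Cl2, 0 °C
Reagents that add atoms: p-toluenesulfonyl chloride, Cc1ccc(cc1)S(Cl)(=O)=O
Why: Sulfonylation of the primary alcohol leaves the quaternary stereocentre untouched (the descriptor changes from R to S only through the priority rules).

**Step 5**
Reactants: 7 [(2S)-2-methyloxiran-2-yl]methyl 4-methylbenzenesulfonate
Product: 9 (2S)-2-(but-3-en-1-yl)-2-methyloxirane, via hydroxy tosylate 8 (not isolated)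
Conditions: allylMgBr (1.3 equiv), CuI (10 mol%), THF, −40 °C; 1 M HCl work-up; then K2CO3, MeOH, 0 °C to rt
Reagents that add atoms: allylmagnesium bromide, C=CC[Mg]Br
Why: Copper-catalysed Grignard opening of the epoxide at its CH2 terminus, followed by base-induced closure of the tertiary alkoxide onto the tosylate (epoxide transposition), extends the chain by three carbons without breaking a bond at the quaternary centre.

**Step 6**
Reactants: 5 2-hydroxy-5-methyl-4,6-bis(triisopropylsilyloxy)benzaldehyde; 9 (2S)-2-(but-3-en-1-yl)-2-methyloxirane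
Product: 10 2-{[(2S)-2-hydroxy-2-methylhex-5-en-1-yl]oxy}-5-methyl-4,6-bis(triisopropylsilyloxy)benzaldehyde
Conditions: 9 (1.5 equiv), K2CO3 (0.3 equiv), DMF, 70 °C
Reagents that add atoms: none
Why: Base-catalysed SN2 opening of the 2,2-disubstituted epoxide by the phenoxide should occur at the unhindered CH2 carbon and give the aryl ether with a free tertiary alcohol, the stereocentre not being involved.

**Step 7**
Reactants: 10 2-{[(2S)-2-hydroxy-2-methylhex-5-en-1-yl]oxy}-5-methyl-4,6-bis(triisopropylsilyloxy)benzaldehyde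
Product: 11 N-tosylhydrazone of 10 (E)
Conditions: TsNHNH2 (1.05 equiv), MeOH, rt
Reagents that add atoms: p-toluenesulfonohydrazide, Cc1ccc(cc1)S(=O)(=O)NN
Why: Hydrazone formation at the only carbonyl group gives a stable, purifiable precursor of the aryl carbene.

**Step 8**
Reactants: 11 N-tosylhydrazone of 10
Product: 13 (2S)-2-[(2S)-2-hydroxyhex-5-en-2-yl]-5-methyl-4,6-bis(triisopropylsilyloxy)-2,3-dihydro-1-benzofuran, via aryldiazomethane 12 (not isolated)
Conditions: [Co(3,5-DitBu-ChenPhyrin)] (3 mol%), Cs2CO3 (2 equiv), toluene, 40 °C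
Reagents that add atoms: none
Why: Cs2CO3 converts the hydrazone into aryldiazomethane 12, which the divalent cobalt porphyrin turns into a trivalent-cobalt carbene radical at C3; 1,5-hydrogen atom transfer from the O1–CH2 group through a six-membered transition state gives an alpha-alkoxy radical at C2, which attacks the Co–C3 bond, forms the C3–C2 bond and releases the catalyst. The closest known reaction type is the intramolecular 1,5-C–H alkylation of aryldiazomethanes generated from aldehyde N-tosylhydrazones at C–H bonds alpha to oxygen or nitrogen under metalloradical or metal-carbene catalysis, which gives 2-substituted 2,3-dihydrobenzofurans, indolines and tetrahydrofurans. The ring closed is the dihydrofuran ring, by 5-exo-tet homolytic substitution at the cobalt-bound carbon after the 1,5-HAT. The new stereocentre C2 is controlled by the chiral cavity of the D2-symmetric amidoporphyrin, which decides which face of the planar C2 radical bonds to C3; the adjacent quaternary carbinol (S, from the chiral pool) makes the two outcomes diastereomers, and the catalyst enantiomer matched to it is used. The step needs site selectivity for the O1–CH2 hydrogens, and the substrate secures it: they are the only alpha-oxy C–H bonds 1,5 to the carbene carbon, the carbinol carbon is quaternary (no beta-hydrogen and no 1,2-hydrogen shift), the silyl ethers offer no activated C–H, and the terminal alkene is eight atoms away.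

**Step 9**
Reactants: 13 (2S)-2-[(2S)-2-hydroxyhex-5-en-2-yl]-5-methyl-4,6-bis(triisopropylsilyloxy)-2,3-dihydro-1-benzofuran
Product: 14 (2S)-2-[(2S)-2-hydroxyhex-5-en-2-yl]-5-methyl-2,3-dihydro-1-benzofuran-4,6-diol
Conditions: TBAF (2.2 equiv), AcOH (2.2 equiv), THF, 0 °C, argon
Reagents that add atoms: none
Why: Fluoride cleaves the two aryl silyl ethers (desilylation), and acetic acid buffering should keep the electron-rich diol and the tertiary alcohol intact.

**Step 10**
Reactants: 14 (2S)-2-[(2S)-2-hydroxyhex-5-en-2-yl]-5-methyl-2,3-dihydro-1-benzofuran-4,6-diol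
Product: 15 1-{(2S)-4,6-dihydroxy-2-[(2S)-2-hydroxyhex-5-en-2-yl]-5-methyl-2,3-dihydro-1-benzofuran-7-yl}-2-methylpropan-1-one
Conditions: EtMgBr (3.1 equiv), toluene/Et2O, 0 °C; then iPrCOCl (1.05 equiv), rt; 1 M HCl work-up
Reagents that add atoms: isobutyryl chloride, CC(C)C(Cl)=O
Why: ortho-C-acylation of a bromomagnesium phenolate by an acid chloride in a weakly coordinating solvent (chelation-controlled Friedel–Crafts-type acylation) can only take C7, the single free ring position, and avoids the protic or Lewis acids that would endanger the tertiary alcohol and the alkene.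

**Step 11**
Reactants: 15 1-{(2S)-4,6-dihydroxy-2-[(2S)-2-hydroxyhex-5-en-2-yl]-5-methyl-2,3-dihydro-1-benzofuran-7-yl}-2-methylpropan-1-one
Product: 17 (2S,5S,7S)-5,7-diallyl-2-[(2S)-2-hydroxyhex-5-en-2-yl]-5-methyl-7-(2-methylpropanoyl)-2,3-dihydro-1-benzofuran-4,6(5H,7H)-dione, via C5-allyl dienone 16 (not isolated)
Conditions: allyl tert-butyl carbonate (2.5 equiv), Pd2(dba)3·CHCl3 (2.5 mol%), DACH-phenyl Trost ligand (7.5 mol%, using the enantiomer that gives (5R)-16), THF, 0 °C to rt
Reagents that add atoms: allyl tert-butyl carbonate, C=CCOC(=O)OC(C)(C)C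
Why: Palladium-catalysed asymmetric allylic alkylation with the phenoxide as carbon nucleophile (Tsuji–Trost allylation with dearomatisation) should first quaternise C5, the ring carbon flanked by both free hydroxyls, on the face chosen by the chiral palladium π-allyl complex, and the now acidic C7–H of the β-tricarbonyl unit of 16 is then allylated in the same pot anti to the C5 allyl group (1,3-relationship across C6), which sets C7 and gives the 5,7-trans-diallyl trione.

**Step 12**
Reactants: 17 (2S,5S,7S)-5,7-diallyl-2-[(2S)-2-hydroxyhex-5-en-2-yl]-5-methyl-7-(2-methylpropanoyl)-2,3-dihydro-1-benzofuran-4,6(5H,7H)-dione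
Product: 18 CNP0250451.1, (2S,5S,7S)-2-[(2S)-2-hydroxy-6-methylhept-5-en-2-yl]-5-methyl-5,7-bis(3-methylbut-2-en-1-yl)-7-(2-methylpropanoyl)-2,3-dihydro-1-benzofuran-4,6(5H,7H)-dione
Conditions: 2-methyl-2-butene (large excess), second-generation Hoveyda–Grubbs catalyst (10 mol%), CH2Cl2, 40 °C, sealed tube
Reagents that add atoms: 2-methyl-2-butene, CC=C(C)C
Why: Olefin cross-metathesis of the three monosubstituted alkenes with excess 2-methyl-2-butene should give the three trisubstituted prenyl-type alkenes with loss of propene, no stereocentre being touched and the product alkenes being inert to further metathesis.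

**Compound list**

1 | 2-methylresorcinol (2-methylbenzene-1,3-diol) | Cc1c(O)cccc1O | starting material
2 | 2-methyl-1,3-bis(triisopropylsilyloxy)benzene | Cc1c(O[Si](C(C)C)(C(C)C)C(C)C)cccc1O[Si](C(C)C)(C(C)C)C(C)C | intermediate
3 | 2-[4-methyl-3,5-bis(triisopropylsilyloxy)phenyl]-4,4,5,5-tetramethyl-1,3,2-dioxaborolane | Cc1c(O[Si](C(C)C)(C(C)C)C(C)C)cc(B2OC(C)(C)C(C)(C)O2)cc1O[Si](C(C)C)(C(C)C)C(C)C | intermediate
4 | 4-methyl-3,5-bis(triisopropylsilyloxy)phenol | Cc1c(O[Si](C(C)C)(C(C)C)C(C)C)cc(O)cc1O[Si](C(C)C)(C(C)C)C(C)C | intermediate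
5 | 2-hydroxy-5-methyl-4,6-bis(triisopropylsilyloxy)benzaldehyde | O=Cc1c(O)cc(O[Si](C(C)C)(C(C)C)C(C)C)c(C)c1O[Si](C(C)C)(C(C)C)C(C)C | intermediate
6 | (R)-2-methylglycidol, [(2R)-2-methyloxiran-2-yl]methanol | OC[C@]1(C)CO1 | starting material
7 | [(2S)-2-methyloxiran-2-yl]methyl 4-methylbenzenesulfonate | Cc1ccc(cc1)S(=O)(=O)OC[C@]1(C)CO1 | intermediate
8 | (2S)-2-hydroxy-2-methylhex-5-en-1-yl 4-methylbenzenesulfonate | Cc1ccc(cc1)S(=O)(=O)OC[C@@](C)(O)CCC=C | intermediate
9 | (2S)-2-(but-3-en-1-yl)-2-methyloxirane | C=CCC[C@@]1(C)CO1 | intermediate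
10 | 2-{[(2S)-2-hydroxy-2-methylhex-5-en-1-yl]oxy}-5-methyl-4,6-bis(triisopropylsilyloxy)benzaldehyde | O=Cc1c(OC[C@@](C)(O)CCC=C)cc(O[Si](C(C)C)(C(C)C)C(C)C)c(C)c1O[Si](C(C)C)(C(C)C)C(C)C | intermediate
11 | N'-[(E)-(2-{[(2S)-2-hydroxy-2-methylhex-5-en-1-yl]oxy}-5-methyl-4,6-bis(triisopropylsilyloxy)phenyl)methylidene]-4-methylbenzenesulfonohydrazide | Cc1ccc(cc1)S(=O)(=O)N/N=C/c1c(OC[C@@](C)(O)CCC=C)cc(O[Si](C(C)C)(C(C)C)C(C)C)c(C)c1O[Si](C(C)C)(C(C)C)C(C)C | intermediate
12 | (2S)-1-[2-(diazomethyl)-4-methyl-3,5-bis(triisopropylsilyloxy)phenoxy]-2-methylhex-5-en-2-ol | [N-]=[N+]=Cc1c(OC[C@@](C)(O)CCC=C)cc(O[Si](C(C)C)(C(C)C)C(C)C)c(C)c1O[Si](C(C)C)(C(C)C)C(C)C | intermediate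
13 | (2S)-2-[(2S)-2-hydroxyhex-5-en-2-yl]-5-methyl-4,6-bis(triisopropylsilyloxy)-2,3-dihydro-1-benzofuran | C=CCC[C@](C)(O)[C@@H]1Cc2c(O1)cc(O[Si](C(C)C)(C(C)C)C(C)C)c(C)c2O[Si](C(C)C)(C(C)C)C(C)C | intermediate
14 | (2S)-2-[(2S)-2-hydroxyhex-5-en-2-yl]-5-methyl-2,3-dihydro-1-benzofuran-4,6-diol | C=CCC[C@](C)(O)[C@@H]1Cc2c(O1)cc(O)c(C)c2O | intermediate
15 | 1-{(2S)-4,6-dihydroxy-2-[(2S)-2-hydroxyhex-5-en-2-yl]-5-methyl-2,3-dihydro-1-benzofuran-7-yl}-2-methylpropan-1-one | C=CCC[C@](C)(O)[C@@H]1Cc2c(O1)c(C(=O)C(C)C)c(O)c(C)c2O | intermediate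
16 | (2S,5R)-5-allyl-6-hydroxy-2-[(2S)-2-hydroxyhex-5-en-2-yl]-5-methyl-7-(2-methylpropanoyl)-3,5-dihydro-1-benzofuran-4(2H)-one (same spatial arrangement at C5 as in 17 and 18; the descriptor differs only through the enol tautomer) | C=CCC[C@](C)(O)[C@@H]1CC2=C(O1)C(C(=O)C(C)C)=C(O)[C@@](C)(CC=C)C2=O | intermediate
17 | (2S,5S,7S)-5,7-diallyl-2-[(2S)-2-hydroxyhex-5-en-2-yl]-5-methyl-7-(2-methylpropanoyl)-2,3-dihydro-1-benzofuran-4,6(5H,7H)-dione | C=CCC[C@](C)(O)[C@@H]1CC2=C(O1)[C@@](CC=C)(C(=O)C(C)C)C(=O)[C@@](C)(CC=C)C2=O | intermediate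
18 | CNP0250451.1, (2S,5S,7S)-2-[(2S)-2-hydroxy-6-methylhept-5-en-2-yl]-5-methyl-5,7-bis(3-methylbut-2-en-1-yl)-7-(2-methylpropanoyl)-2,3-dihydro-1-benzofuran-4,6(5H,7H)-dione | CC(C)=CCC[C@](C)(O)[C@@H]1CC2=C(O1)[C@@](CC=C(C)C)(C(=O)C(C)C)C(=O)[C@@](C)(CC=C(C)C)C2=O | target

**Step count and risks**

Total step count: 12. Longest linear sequence: 10 steps (steps 1, 2, 3, 6, 7, 8, 9, 10, 11, 12); steps 4 and 5 form the side branch.

Steps most likely to fail:

1. Step 11. C-allylation may go to the ring-fusion carbon C3a or stay on oxygen instead of C5, the catalyst may discriminate the faces of the planar phenoxide at C5 only weakly, and delivery at C7 anti to the C5 allyl group may be incomplete. Fallback, setting out from 15 and coming back at 17: C5 is quaternised by ion-pair catalysis instead (allyl bromide, CsOH·H2O, a cinchonidinium-derived phase-transfer catalyst, toluene/CHCl3, −50 °C), and 16 is isolated. Mitsunobu O-allylation of its enol (allyl alcohol, PPh3, DIAD, THF, 0 °C) gives the allyl enol ether (2S,5R)-5-allyl-6-(allyloxy)-2-[(2S)-2-hydroxyhex-5-en-2-yl]-5-methyl-7-(2-methylpropanoyl)-3,5-dihydro-1-benzofuran-4(2H)-one F1. Heating (toluene, 100 °C) moves the allyl group from O6 to C7 by Claisen rearrangement, suprafacially and on the face away from the C5 allyl group, to give 17.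

2. Step 8. The carbene radical may be lost to azine formation or intermolecular paths before the 1,5-hydrogen transfer, and facial selectivity of the ring closure beside the quaternary carbinol may be low. Fallback, setting out from 4 and coming back at 13: the dihydrofuran ring is closed at its O1–C2 bond instead, by a phenoxide that opens an epoxide whose two carbons carry the configurations of C2 and of the carbinol carbon, both set by an asymmetric epoxidation. trans-Hydroalumination/iodination of but-2-yn-1-ol (NaAlH2(OCH2CH2OMe)2, THF, then I2) gives (2Z)-3-iodobut-2-en-1-ol F2. Cross-coupling with but-3-enylmagnesium bromide (Pd(PPh3)4 cat., THF, retention of geometry) gives (2Z)-3-methylhepta-2,6-dien-1-ol F3, and PBr3 (Et2O, 0 °C) converts it into (2Z)-1-bromo-3-methylhepta-2,6-diene F4. ortho-C-Alkylation of the sodium phenoxide of 4 with this bromide (NaH, toluene) gives 4-methyl-2-[(2Z)-3-methylhepta-2,6-dien-1-yl]-3,5-bis(triisopropylsilyloxy)phenol F5. Shi epoxidation of the trisubstituted alkene (fructose-derived ketone of the series that gives the (2R,3S)-oxirane, KHSO5 as Oxone, pH 10.5) gives 2-{[(2R,3S)-3-(but-3-en-1-yl)-3-methyloxiran-2-yl]methyl}-4-methyl-3,5-bis(triisopropylsilyloxy)phenol F6. On treatment with base (NaH, THF, 0 °C) the phenoxide of this epoxide opens the oxirane at its CH carbon with inversion (5-exo) to give 13.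

3. Step 10. Acylation may occur on the phenol oxygens or on the tertiary alkoxide instead of at C7. Fallback, setting out from 14 and coming back at 15: the magnesium-mediated ortho-formylation of step 3 (MgCl2, Et3N, (CH2O)n, MeCN) puts an aldehyde on C7 to give (2S)-4,6-dihydroxy-2-[(2S)-2-hydroxyhex-5-en-2-yl]-5-methyl-2,3-dihydro-1-benzofuran-7-carbaldehyde F7. Isopropylmagnesium chloride (excess, THF, −20 °C) adds to it to give (2S)-7-(1-hydroxy-2-methylpropyl)-2-[(2S)-2-hydroxyhex-5-en-2-yl]-5-methyl-2,3-dihydro-1-benzofuran-4,6-diol F8 (both epimers at the new carbinol). MnO2 (CH2Cl2, rt) oxidises the benzylic alcohol to ketone 15.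

**Further compounds**

F1 | step 11 | (2S,5R)-5-allyl-6-(allyloxy)-2-[(2S)-2-hydroxyhex-5-en-2-yl]-5-methyl-7-(2-methylpropanoyl)-3,5-dihydro-1-benzofuran-4(2H)-one | C=CCC[C@](C)(O)[C@@H]1CC2=C(O1)C(C(=O)C(C)C)=C(OCC=C)[C@@](C)(CC=C)C2=O
F2 | step 8 | (2Z)-3-iodobut-2-en-1-ol | OC/C=C(/C)I
F3 | step 8 | (2Z)-3-methylhepta-2,6-dien-1-ol | OC/C=C(/C)CCC=C
F4 | step 8 | (2Z)-1-bromo-3-methylhepta-2,6-diene | BrC/C=C(/C)CCC=C
F5 | step 8 | 4-methyl-2-[(2Z)-3-methylhepta-2,6-dien-1-yl]-3,5-bis(triisopropylsilyloxy)phenol | Oc1cc(O[Si](C(C)C)(C(C)C)C(C)C)c(C)c(O[Si](C(C)C)(C(C)C)C(C)C)c1C/C=C(/C)CCC=C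
F6 | step 8 | 2-{[(2R,3S)-3-(but-3-en-1-yl)-3-methyloxiran-2-yl]methyl}-4-methyl-3,5-bis(triisopropylsilyloxy)phenol | C=CCC[C@]1(C)O[C@@H]1Cc1c(O)cc(O[Si](C(C)C)(C(C)C)C(C)C)c(C)c1O[Si](C(C)C)(C(C)C)C(C)C
F7 | step 10 | (2S)-4,6-dihydroxy-2-[(2S)-2-hydroxyhex-5-en-2-yl]-5-methyl-2,3-dihydro-1-benzofuran-7-carbaldehyde | C=CCC[C@](C)(O)[C@@H]1Cc2c(O1)c(C=O)c(O)c(C)c2O
F8 | step 10 | (2S)-7-(1-hydroxy-2-methylpropyl)-2-[(2S)-2-hydroxyhex-5-en-2-yl]-5-methyl-2,3-dihydro-1-benzofuran-4,6-diol (both epimers at the new carbinol) | C=CCC[C@](C)(O)[C@@H]1Cc2c(O1)c(C(O)C(C)C)c(O)c(C)c2O
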